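**Plan**
- Retrosynthetic cuts, last to first: C3–Br (from a C3 silyl ether), C7=C15 (from a C7 ketone), C8–C9 together with C10–Br (ring A), C6–C11 (ester-enolate Claisen of a prenyl ester), and the isopropenyl group of (S)-limonene (degraded to the C7 carboxyl).
- Enabling feature: the neopentyl secondary bromide at C10 lies two atoms from C8, the carbon next to sp2 C7. With C7 as a ketone, a C8 radical adding to a C9=C10 vinyl group on C11 forms C8–C9, closes ring A (C6–C11) 6-endo, and leaves a C10 radical that is capped by bromine atom transfer.
- Forward order: ring B is the limonene ring (trans epoxide, chloride opening at C2, silyl ether at C3). The Claisen step joins C11/C10/C9 to C6, the acid becomes the bromomethyl ketone, ring A closes, and methylenation and the C3 bromide finish the route.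
- Stereochemistry: C2 and C3 are relayed from the limonene stereocentre (bromohydrin, epoxide, trans-diaxial chloride opening). C6 is set in the Claisen step anti to the axial C2–Cl, C10 by equatorial bromine transfer, and C3–Br by retention through a chloronium ion.

Key step: step 10

Remark on the chemistry: chamigrene numbering is used for the skeleton (C6 spiro; ring B C1–C5 with C2 = CHCl and C3 = CMeX; ring A C7–C11 with C10 = CHBr and C11 = CMe2; C15 the exocyclic methylene). The ring B chair with axial C2–Cl and axial C3–O is assumed to persist from 4 to 17.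

**Step 1**
Reactants: 1 (S)-limonene
Product: 3 trans-limonene oxide (1R,4S,6S), via bromohydrin 2 (not isolated)
Conditions: NBS, acetone/H2O, 0 °C; then aq. NaOH, 60 °C
Reagents that add atoms: water, O (supplies the epoxide oxygen); N-bromosuccinimide, O=C1CCC(=O)N1Br (its bromine is present only in intermediate 2)
Why: Bromohydrin formation followed by intramolecular Williamson closure: the ring alkene is the more nucleophilic one, water opens the reversibly formed bromonium ion at the tertiary carbon in the trans-diaxial sense that keeps the isopropenyl group equatorial, and base then closes the epoxide with its oxygen cis to the isopropenyl group, so both new stereocentres are relayed from the limonene stereocentre.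

**Step 2**
Reactants: 3 trans-limonene oxide
Product: 4 (1R,2R,4S)-2-chloro-1-methyl-4-(prop-1-en-2-yl)cyclohexan-1-ol
Conditions: LiCl, AcOH, THF, rt
Reagents that add atoms: lithium chloride, [Li+].[Cl-]
Why: Nucleophilic epoxide opening under Fürst–Plattner control: with the isopropenyl group equatorial the trans-diaxial pathway of this epoxide leads to the secondary carbon C2, which chloride attacks with inversion, giving the chlorohydrin with axial Cl at C2 and axial tertiary OH at C3 (2R,3R in target numbering).

**Step 3**
Reactants: 4 chlorohydrin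
Product: 5 {[(1R,2R,4S)-2-chloro-1-methyl-4-(prop-1-en-2-yl)cyclohexyl]oxy}triethylsilane
Conditions: Et3SiOTf, 2,6-lutidine, CH2Cl2, −78 to 0 °C
Reagents that add atoms: triethylsilyl trifluoromethanesulfonate, CC[Si](CC)(CC)OS(=O)(=O)C(F)(F)F
Why: Silylation of a hindered tertiary alcohol with a silyl triflate and a weak, non-nucleophilic base is standard, and the base is too weak to re-close the chlorohydrin to the epoxide.

**Step 4**
Reactants: 5 silyl ether
Product: 6 1-[(1S,3R,4R)-3-chloro-4-methyl-4-(triethylsilyloxy)cyclohexyl]ethan-1-one
Conditions: O3, CH2Cl2/MeOH, −78 °C; then Me2S, −78 °C to rt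
Reagents that add atoms: ozone, [O-][O+]=O
Why: Ozonolysis with reductive work-up cleaves the only C=C bond to the methyl ketone, and the silyl ether and the alkyl chloride are inert to ozone.

**Step 5**
Reactants: 6 methyl ketone
Product: 7 (1S,3R,4R)-3-chloro-4-methyl-4-(triethylsilyloxy)cyclohexane-1-carboxylic acid
Conditions: Br2, NaOH, H2O/1,4-dioxane, 0 °C to rt; then 1 M HCl to pH 4, 0 °C
Reagents that add atoms: sodium hydroxide, [Na+].[OH-] (supplies the carboxyl OH oxygen)
Why: Haloform degradation: exhaustive bromination of the methyl group and hydroxide-induced C–C cleavage give the acid, the tertiary silyl ether and the secondary chloride tolerate cold aqueous base, and any epimerisation next to the carbonyl is harmless because this centre is planarised in step 7.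

**Step 6**
Reactants: 7 acid; 8 prenol
Product: 9 3-methylbut-2-en-1-yl (1S,3R,4R)-3-chloro-4-methyl-4-(triethylsilyloxy)cyclohexane-1-carboxylate
Conditions: DCC, DMAP (cat.), CH2Cl2, 0 °C to rt
Reagents that add atoms: none
Why: Steglich esterification under neutral carbodiimide conditions leaves the silyl ether and the chloride untouched.

**Step 7**
Reactants: 9 prenyl ester
Product: 12 (1R,3R,4R)-3-chloro-4-methyl-1-(2-methylbut-3-en-2-yl)-4-(triethylsilyloxy)cyclohexane-1-carboxylic acid, via silyl ketene acetal 10 (not isolated), via trimethylsilyl ester 11 (not isolated)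
Conditions: LiN(iPr)2, Me3SiCl, THF, −78 °C; then 65 °C; 1 M HCl work-up
Reagents that add atoms: chlorotrimethylsilane, C[Si](C)(C)Cl (silyl group present only in intermediates 10 and 11)
Why: Ireland–Claisen rearrangement: in-situ silylation traps the ester enolate at −78 °C before it can displace chloride, and the [3,3] shift of the exocyclic silyl ketene acetal joins C11 to C6 on the equatorial face of the ring B chair because the axial face is blocked by the 1,3-diaxial C2 chlorine, so the dimethylallyl group ends trans to Cl and cis to the C3 oxygen (the C6 configuration of the target), vicinal quaternary carbons being within the known scope of this rearrangement.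

**Step 8**
Reactants: 12 acid
Product: 13 1-[(1R,3R,4R)-3-chloro-4-methyl-1-(2-methylbut-3-en-2-yl)-4-(triethylsilyloxy)cyclohexyl]ethan-1-one
Conditions: MeLi (3 equiv), Et2O, 0 °C to rt; inverse quench into cold aq. NH4Cl
Reagents that add atoms: methyllithium, [Li]C
Why: Ketone synthesis from a carboxylic acid with excess organolithium: the gem-diolate formed from the carboxylate and MeLi does not collapse until the quench, the small nucleophile can reach this neopentyl carboxyl group, and the chloride, vinyl group and silyl ether are inert; the new methyl carbon is C8.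

**Step 9**
Reactants: 13 methyl ketone
Product: 15 2-bromo-1-[(1R,3R,4R)-3-chloro-4-methyl-1-(2-methylbut-3-en-2-yl)-4-(triethylsilyloxy)cyclohexyl]ethan-1-one, via silyl enol ether 14 (not isolated)
Conditions: LiN(iPr)2, Me3SiCl, THF, −78 °C; then NBS, THF, −78 to 0 °C
Reagents that add atoms: N-bromosuccinimide, O=C1CCC(=O)N1Br; chlorotrimethylsilane, C[Si](C)(C)Cl (silyl group present only in intermediate 14)
Why: Regiospecific alpha-bromination through the silyl enol ether: C6 is quaternary, so enolisation can only occur towards the methyl group, and NBS brominates the electron-rich enol ether much faster than the hindered vinyl group.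

**Step 10**
Reactants: 15 bromomethyl ketone
Product: 16 (4S,6R,8R,9R)-4-bromo-8-chloro-5,5,9-trimethyl-9-(triethylsilyloxy)spiro[5.5]undecan-1-one
Conditions: Et3B (0.3 equiv in portions), air, benzene (0.1 M), rt
Reagents that add atoms: none
Why: Ethyl radicals from Et3B and oxygen abstract bromine from 15; the electrophilic C8 radical (alpha to the C7 carbonyl) adds to the terminal vinyl carbon C9, and the resulting secondary C10 radical takes bromine from the weak C–Br bond of a further molecule of 15, which forms C10–Br and carries the chain. The closest known reaction type is the halogen atom-transfer radical cyclisation of alpha-halo ketones (Kharasch-type atom transfer made intramolecular), in which 2-oxohex-5-enyl radicals with the carbonyl group inside the forming ring close in the 6-endo mode. Ring A (C6–C11) therefore closes 6-endo-trig through the new C8–C9 bond; 5-exo attack at C10 is disfavoured by the in-ring carbonyl and by the adjacent quaternary C11, and the two quaternary carbons C6 and C11 in the chain accelerate closure over intermolecular addition. The one new stereocentre, C10, is set in the bromine transfer: the chair of ring A that turns the C7 carbonyl oxygen away from the axial C2 chlorine has C1 of ring B axial on ring A, C1 blocks the axial face of the C10 radical, and the bulky bromine donor attacks equatorially, cis to C5, which gives 10S. The step needs 6-endo regioselectivity, equatorial bromine delivery and a chain that outruns reduction; these rest on the substitution pattern just described, on the saturated ring B (no second radical acceptor, tertiary oxygen still silylated and not yet a bromide) and on running at about 0.1 M with repeated small charges of initiator.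

**Step 11**
Reactants: 16 spiro ketone
Product: 17 {[(2R,3R,6S,8S)-8-bromo-2-chloro-3,7,7-trimethyl-11-methylidenespiro[5.5]undecan-3-yl]oxy}triethylsilane
Conditions: Cp2TiMe2, toluene, 70 °C, dark
Reagents that add atoms: dimethyltitanocene Cp2TiMe2, [CH3-].[CH3-].[Ti+4].c1cc[cH-]c1.c1cc[cH-]c1
Why: Petasis methylenation: Cp2Ti=CH2 formed thermally from Cp2TiMe2 olefinates hindered, enolisable ketones through an oxatitanacyclobutane, and because the reagent is not basic the gamma-bromo ketone cannot enolise and close to a cyclopropane.

**Step 12**
Reactants: 17 methylidene silyl ether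
Product: 18 target, (2S,6S,8R,9R)-2,9-dibromo-8-chloro-1,1,9-trimethyl-5-methylidenespiro[5.5]undecane
Conditions: Ph3PBr2, 2,6-di-tert-butylpyridine (cat.), CH2Cl2, −20 to 0 °C
Reagents that add atoms: dibromotriphenylphosphorane, BrP(Br)(c1ccccc1)(c1ccccc1)c1ccccc1
Why: Direct silyl ether to bromide exchange with Ph3PBr2: the alkoxyphosphonium salt at tertiary C3 ionises with anchimeric assistance from the antiperiplanar axial C2 chlorine, and bromide opens the bridged chloronium ion at the more substituted carbon from the face opposite to chlorine, so substitution proceeds with retention and places Br at C3 trans to Cl (3R in chamigrene numbering).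

**Compound list**
1 | (S)-limonene, (4S)-1-methyl-4-(prop-1-en-2-yl)cyclohex-1-ene | CC1=CC[C@H](CC1)C(C)=C | starting material
2 | (1R,2R,4S)-2-bromo-1-methyl-4-(prop-1-en-2-yl)cyclohexan-1-ol (bromohydrin) | C=C(C)[C@H]1CC[C@@](C)(O)[C@H](Br)C1 | intermediate
3 | trans-limonene oxide, (1R,4S,6S)-1-methyl-4-(prop-1-en-2-yl)-7-oxabicyclo[4.1.0]heptane (epoxide oxygen cis to isopropenyl) | C=C(C)[C@H]1CC[C@@]2(C)O[C@H]2C1 | intermediate
4 | (1R,2R,4S)-2-chloro-1-methyl-4-(prop-1-en-2-yl)cyclohexan-1-ol | C=C(C)[C@H]1CC[C@@](C)(O)[C@H](Cl)C1 | intermediate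
5 | {[(1R,2R,4S)-2-chloro-1-methyl-4-(prop-1-en-2-yl)cyclohexyl]oxy}triethylsilane | C=C(C)[C@H]1CC[C@@](C)(O[Si](CC)(CC)CC)[C@H](Cl)C1 | intermediate
6 | 1-[(1S,3R,4R)-3-chloro-4-methyl-4-(triethylsilyloxy)cyclohexyl]ethan-1-one | CC(=O)[C@H]1CC[C@@](C)(O[Si](CC)(CC)CC)[C@H](Cl)C1 | intermediate
7 | (1S,3R,4R)-3-chloro-4-methyl-4-(triethylsilyloxy)cyclohexane-1-carboxylic acid | OC(=O)[C@H]1CC[C@@](C)(O[Si](CC)(CC)CC)[C@H](Cl)C1 | intermediate
8 | prenol, 3-methylbut-2-en-1-ol | CC(C)=CCO | starting material
9 | 3-methylbut-2-en-1-yl (1S,3R,4R)-3-chloro-4-methyl-4-(triethylsilyloxy)cyclohexane-1-carboxylate | CC(C)=CCOC(=O)[C@H]1CC[C@@](C)(O[Si](CC)(CC)CC)[C@H](Cl)C1 | intermediate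
10 | O-prenyl O-trimethylsilyl ketene acetal of 9, triethyl{[(1R,2R)-2-chloro-1-methyl-4-{[(3-methylbut-2-en-1-yl)oxy](trimethylsilyloxy)methylidene}cyclohexyl]oxy}silane (double-bond geometry of no consequence) | CC(C)=CCOC(O[Si](C)(C)C)=C1CC[C@@](C)(O[Si](CC)(CC)CC)[C@H](Cl)C1 | intermediate
11 | trimethylsilyl (1R,3R,4R)-3-chloro-4-methyl-1-(2-methylbut-3-en-2-yl)-4-(triethylsilyloxy)cyclohexane-1-carboxylate | C[Si](C)(C)OC(=O)[C@]1(C(C)(C)C=C)CC[C@@](C)(O[Si](CC)(CC)CC)[C@H](Cl)C1 | intermediate
12 | (1R,3R,4R)-3-chloro-4-methyl-1-(2-methylbut-3-en-2-yl)-4-(triethylsilyloxy)cyclohexane-1-carboxylic acid | OC(=O)[C@]1(C(C)(C)C=C)CC[C@@](C)(O[Si](CC)(CC)CC)[C@H](Cl)C1 | intermediate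
13 | 1-[(1R,3R,4R)-3-chloro-4-methyl-1-(2-methylbut-3-en-2-yl)-4-(triethylsilyloxy)cyclohexyl]ethan-1-one | CC(=O)[C@]1(C(C)(C)C=C)CC[C@@](C)(O[Si](CC)(CC)CC)[C@H](Cl)C1 | intermediate
14 | triethyl{[(1R,2R,4R)-2-chloro-1-methyl-4-(2-methylbut-3-en-2-yl)-4-[1-(trimethylsilyloxy)ethenyl]cyclohexyl]oxy}silane (silyl enol ether) | C=C(O[Si](C)(C)C)[C@]1(C(C)(C)C=C)CC[C@@](C)(O[Si](CC)(CC)CC)[C@H](Cl)C1 | intermediate
15 | 2-bromo-1-[(1R,3R,4R)-3-chloro-4-methyl-1-(2-methylbut-3-en-2-yl)-4-(triethylsilyloxy)cyclohexyl]ethan-1-one (key-step precursor) | BrCC(=O)[C@]1(C(C)(C)C=C)CC[C@@](C)(O[Si](CC)(CC)CC)[C@H](Cl)C1 | intermediate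
16 | (4S,6R,8R,9R)-4-bromo-8-chloro-5,5,9-trimethyl-9-(triethylsilyloxy)spiro[5.5]undecan-1-one (key-step product; C7 ketone, C10 bromide) | O=C1CC[C@H](Br)C(C)(C)[C@]12CC[C@@](C)(O[Si](CC)(CC)CC)[C@H](Cl)C2 | intermediate
17 | {[(2R,3R,6S,8S)-8-bromo-2-chloro-3,7,7-trimethyl-11-methylidenespiro[5.5]undecan-3-yl]oxy}triethylsilane | C=C1CC[C@H](Br)C(C)(C)[C@]12CC[C@@](C)(O[Si](CC)(CC)CC)[C@H](Cl)C2 | intermediate
18 | (2S,6S,8R,9R)-2,9-dibromo-8-chloro-1,1,9-trimethyl-5-methylidenespiro[5.5]undecane; chamigrene numbering (2R,3R,6S,10S) | C=C1CC[C@H](Br)C(C)(C)[C@]12CC[C@@](C)(Br)[C@H](Cl)C2 | target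

**Totals**
Total step count: 12. Longest linear sequence: 12 steps from (S)-limonene (prenol enters at step 6).

**Steps most likely to fail**

Step 10 (key step). Bromine transfer from 15 to the hindered secondary C10 radical may be too slow to sustain the chain, so that the cyclised radical is reduced or couples, or bromine may be delivered to both faces of C10. The fallback replaces bromine transfer by degenerative xanthate transfer while forming the same C8–C9 bond and ring. It sets out from 15: displacement of the primary bromide with KSC(S)OEt in acetone at 0 °C gives the keto xanthate F1. Heating F1 with dilauroyl peroxide in 1,2-dichloroethane closes ring A 6-endo with transfer of the xanthate group to C10 and gives the spiro ketone C10 xanthate F2. Radical exchange of the xanthate for bromine with ethyl 2-bromo-2-methylpropanoate and a peroxide initiator in refluxing chlorobenzene, in which the same C10 radical is brominated on its equatorial face by a much better bromine donor, returns to the route at 16.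

Step 12. The C3 cation may lose a proton (towards C4 or the C3 methyl) instead of capturing bromide, and the HBr so released may protonate or hydrobrominate the C7 exocyclic alkene. The fallback installs the tertiary bromide before the alkene exists. It sets out from 16: anhydrous HBr in CH2Cl2 at −40 °C converts the tertiary silyl ether into the bromide under conditions in which any alkene formed by elimination is re-hydrobrominated in the Markovnikov sense, with the same chloronium and axial-attack control, giving the dibromo chloro ketone F3. Methylenation of F3 with Cp2TiMe2 as in step 11 comes back to the route at the target 18.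

Step 11. The neopentyl C7 carbonyl next to the spiro carbon may react too slowly with Cp2Ti=CH2, so that decomposition of the reagent or thermal loss of HBr takes over. The fallback is a two-stage Peterson olefination. It sets out from 16: addition of Me3SiCH2Li in the presence of CeCl3 in THF at −78 °C gives the beta-hydroxysilane F4, and acid-induced anti elimination (BF3·OEt2, CH2Cl2, −78 °C) can give only the exocyclic alkene and returns to the route at 17.

**Further compounds**
F1 | step 10 | O-ethyl S-{2-[(1R,3R,4R)-3-chloro-4-methyl-1-(2-methylbut-3-en-2-yl)-4-(triethylsilyloxy)cyclohexyl]-2-oxoethyl} carbonodithioate (keto xanthate) | CCOC(=S)SCC(=O)[C@]1(C(C)(C)C=C)CC[C@@](C)(O[Si](CC)(CC)CC)[C@H](Cl)C1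
F2 | step 10 | O-ethyl S-[(4S,6R,8R,9R)-8-chloro-5,5,9-trimethyl-1-oxo-9-(triethylsilyloxy)spiro[5.5]undecan-4-yl] carbonodithioate (spiro ketone C10 xanthate) | O=C1CC[C@H](SC(=S)OCC)C(C)(C)[C@]12CC[C@@](C)(O[Si](CC)(CC)CC)[C@H](Cl)C2
F3 | step 12 | (4S,6R,8R,9R)-4,9-dibromo-8-chloro-5,5,9-trimethylspiro[5.5]undecan-1-one (dibromo chloro ketone) | O=C1CC[C@H](Br)C(C)(C)[C@]12CC[C@@](C)(Br)[C@H](Cl)C2
F4 | step 11 | (4S,6R,8R,9R)-4-bromo-8-chloro-5,5,9-trimethyl-9-(triethylsilyloxy)-1-[(trimethylsilyl)methyl]spiro[5.5]undecan-1-ol (beta-hydroxysilane, configuration at the carbinol carbon not defined) | C[Si](C)(C)CC1(O)CC[C@H](Br)C(C)(C)[C@]12CC[C@@](C)(O[Si](CC)(CC)CC)[C@H](Cl)C2
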